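The numbers in the tables were generated by integration with made-up constants.

If you count what the first end groups did instead of forming links, your hunch that more second end groups would pay can be given a number, so I tried that.

the same everywhere: first end groups 1.5 M
- ochre: second end groups 0.75 M; run made earlier
- red: second end groups 2.1 M; run made earlier
- south: second end groups 1.20 M; time 2.0 h
- south-east: second end groups 1.50 M; time 2.0 h
- south-west: second end groups 2.50 M; time 2.0 h

- ochre (time / min: links / %, first end groups / %): 10.0: 16.2, 66.8; 30.0: 27.3, 39.0; 60.0: 37.4, 23.4; 80.0: 37.7, 21.0; 120: 37.6, 13.3
- red (time / min: links / %, first end groups / %): 10.0: 36.4, 47.5; 30.0: 60.6, 19.3; 60.0: 72.2, 7.0; 80.0: 73.4, 5.5; 120: 74.5, 4.1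

(each reading ± 1 percentage point)

- "hardly changes" means that all values lie within two and a half points (for a concentration: within two and a half percent of the largest)

1. amount of links at the end, in percent of the first end groups charged for south, south-east, south-west, in this order
2. how that number moves from the first to the last of them (rises, then falls / falls, then rises / falls all the way / hardly changes / rises all the way)

I took the last readings, at 120 min, which is the asked time, and used the split: links made per first end group lost some other way, a selectivity factor. A split of 1 was my zero, the even case. Taking links and leftover first end groups from the charge gave the lost part, so the ochre run read 0.766, below even, and the red run read 3.48, above it. Between those runs the split climbed with the charge of second end groups raised to the power 1.47, the steepness, a reading that carries their scatter.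

The steepness gave me splits of 1.53 for south, 2.12 for south-east and 4.50 for south-west, which lies beyond the red run. A similar line through the leftovers, with power −1.14, left 7.77%, 6.02% and 3.36%. Dividing what was consumed by the split, I committed to 55.8%, 63.9% and 79.1%.

The forecast, reckoned differently, said 52%, 60% and 79%, that the number rises all the way, and “I see no sign of a maximum”.

The simulation gave 56.3%, 64.4% and 78.9%, and the number rises all the way.

    first end groups + second end groups ⇌ links + by-product (K = 25.0, k = 0.0307 M⁻¹ min⁻¹)
    2 first end groups → self-condensation product (k = 0.00947 M⁻¹ min⁻¹)

The split came to 1.62 in south, against 1.53 from the steepness, and to 4.35 in south-west, against 4.50. The lost part was the self-condensation product, 18.1% of the first end groups charged in south-west at the end. Removing the reaction of two first end groups to self-condensation product in south-west lifted links from 78.9% to 94.5%, so self-condensation is the main reason for the shortfall there. The way back from links to first end groups and second end groups was a part of that shortfall: with it removed instead, south-west gave 82.0%.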